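## Structural features

The target is a 2H-chromene: benzene ring A is fused through C4a and C8a to 2H-pyran ring B, which holds the ether oxygen O1 on C8a and a styrene-type C3=C4 double bond. Ring A carries an acetyl group at C6 and a hydroxyl at C7, an ortho-hydroxyacetophenone whose phenol is hydrogen-bonded to the ketone and sits meta to O1 as in a resorcinol. C2 is the only stereocentre; it is quaternary and R-configured, bears O1, the vinylic C3, a methyl group and a CH2O arm, and has no neighbouring stereocentre. The CH2O arm is esterified with (E)-ferulic acid, a cinnamate with a free guaiacol-type phenol. Fragile points are the ester (base, transesterification), the E-cinnamate and the electron-rich C3=C4 bond (acid, radicals, hydrogenation), the two phenols (oxidants), and the allylic tertiary aryl ether at C2, which can lose configuration by 6π electrocyclic ring opening under light or strong heating. The real difficulty is the oxygenated quaternary stereocentre, whose methyl and CH2O substituents differ only in oxidation level; any reaction at a CH2 next to it must avoid carbanion character (expulsion of O1) and radical character (rearrangement onto C3=C4). The key step exploits this near-symmetry: C2 with both one-carbon arms is the carbonyl carbon of acetonide-protected dihydroxyacetone, C3 and C4 are the acetyl group of an ortho-hydroxyacetophenone, and O1 is its ortho phenol oxygen, so ring B closes in one operation as an achiral spirochromanone.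

## Logic of the disconnections

21 to 20: the two phenolic O–H bonds are replaced by O–Si bonds. Both phenols stay masked until the end, so the last step is a buffered fluoride treatment that must not touch the cinnamate ester or the chromene.

20 to 16 and 19: the ester C–O bond between the C2 arm and the cinnamoyl carbonyl is cut. This is the convergent cut and removes ten carbons; the forward step must acylate a neopentyl-type primary alcohol, which is why 19 (from 17) has its phenol capped.

16 to 14: the C6–acetyl bond is cut and the acetyl group is replaced by bromine. The bromide marks C6 from the start and is inert to hydride, whereas a ketone would be reduced in the deoxygenation; the demand is a palladium coupling on a compound that already carries the stereocentre.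

14 to 12 to 11: a C–H bond of the C2 methyl group is replaced by a C–O bond, and the other arm is acetylated. The forward deoxygenation is planned as a closed-shell hydride substitution of a triflate, which cannot eliminate because C2 has no hydrogen. A diazene route through the aldehyde tosylhydrazone or a radical deoxygenation was set aside: both pass through a primary radical or carbanion flanked by O1 and C3=C4, inviting vinyl migration, ring expansion or expulsion of the aryloxide. The demand is that hydride delivery outruns attack by the neighbouring oxygen.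

11 to 9: the acetyl C–O bond is cut and the stereocentre disappears, since 9 has two identical arms. The forward step must distinguish enantiotopic CH2OH groups, which is work for a lipase.

9 to 8: the two acetal C–O bonds are restored. The diol stays masked until C3=C4 exists, because a C4 cation in the presence of a free hydroxymethyl group would be trapped as a bridged ether.

8 to 6 to 5: C3=C4 is traced back to a C4 carbinol and then to the C4 ketone. This is done on achiral material, because a chroman-4-one with a stereogenic C2 could racemise by retro-oxa-Michael opening.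

5 to 2 and 3 (through 4): the C2–C3 and O1–C2 bonds are cut. This is the main simplification: ring B and the quaternary carbon come from two small achiral compounds.

2 to 1: the O–Si bond at the para oxygen is cut. Capping this hydroxyl before the annulation costs no extra step, since the same group is needed for the C4 reduction and all later steps, and it removes the para-phenoxide that would deactivate the acetyl group.

## Other disconnections considered

Alternative 1: The cut runs through ring A at C5–C6 and C7–C8, so the resorcinol ring is built. In the forward step the α-methylene ketone (R)-7-(tert-butyldimethylsilyloxy)-6-hydroxy-6-methyl-3-methylideneheptan-2-one A1 would take up dimethyl malonate A2 under alkoxide base (Michael addition). The methyl ketone enolate would then close onto one ester (Claisen) to give methyl 5-[(R)-4-(tert-butyldimethylsilyloxy)-3-hydroxy-3-methylbutyl]-2,4-dioxocyclohexane-1-carboxylate A3.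
- In its favour: the oxygen pattern and the C6 carbon substituent are placed without any regiochemical question. The stereocentre arrives with its methyl group, from an acyclic tertiary alcohol made by reagent-controlled chemistry of predictable sense. On both points (no deoxygenation beside C2, no enzyme of unknown preference) it is better than the chosen plan.
- Against it: A3 is a mixture of ring epimers at the wrong oxidation level. It still needs aromatisation, closure of ring B by condensing the tertiary alcohol with the C8a carbonyl, conversion of the ester into the acetyl group, and dehydrogenation of a chroman to install C3=C4 next to a free phenol. A1 is prone to polymerisation.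
- Comparison: mechanistically the two polar C–C bond formations are as reliable as the annulation chosen here. Structurally it solves ring A but leaves ring B and the alkene open, and it is clearly longer.

Alternative 2: The cut is the O1–C8a bond. In the forward step the tertiary alkoxide of (R,Z)-1-{2,4-difluoro-5-[3-hydroxy-4-(4-methoxybenzyloxy)-3-methylbut-1-enyl]phenyl}ethanone A4 would displace the fluoride para to the acetyl group by addition–elimination, giving (R)-1-[7-fluoro-2-(4-methoxybenzyloxymethyl)-2-methyl-2H-chromen-6-yl]ethanone A5.
- In its favour: the acetyl group, the C3=C4 bond and the complete stereocentre are in place before ring closure. It needs no reduction and dehydration, no bromide-to-acetyl exchange and no deoxygenation, and is better than the chosen plan on all three. Only the para fluoride can be reached through a six-membered transition state. The step count should be equal or slightly lower.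
- Against it: an enantiopure acyclic tertiary alcohol with a Z-styrene must be made first, including an alkyne semi-reduction beside an aryl ketone. The strongly basic closure meets an enolisable methyl ketone and a second activated fluoride, so aldol condensation and intermolecular substitution can compete. The remaining fluorine must then be exchanged for hydroxyl, and the benzyl-type ether removed in the presence of the chromene.
- Comparison: absolute configuration rests on the precursor and is more predictable than an enzymatic choice, which is a point in its favour. The chosen plan starts from cheap achiral compounds and confines the stereochemical risk to one screenable step.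

Alternative 3: The cut is C4a–C5 and C6–C7, ring A being made by cycloaddition. In the forward step the diene (R)-tert-butyl{[6-(2,2-bis(trimethylsilyloxy)ethenyl)-2-methyl-3,4-dihydro-2H-pyran-2-yl]methoxy}dimethylsilane A6 would add but-3-yn-2-one A7 in a (4+2) reaction. Loss of a silanol would aromatise the adduct to (R)-1-[2-(tert-butyldimethylsilyloxymethyl)-7-hydroxy-2-methylchroman-6-yl]ethanone A8.
- In its favour: the acetyl group and the C7 hydroxyl are set in one step, with regiochemistry dictated by the polarisation of the ketene acetal diene. This is better than the chosen route's bromide-to-acetyl exchange and phenol protection. The stereocentre is complete from the start.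
- Against it: A6 is a moisture-sensitive bis-silyl ketene acetal, and its enantiopure dihydropyran precursor needs a multi-step synthesis of its own. A8 is a chroman, so C3=C4 must still be introduced by benzylic dehydrogenation next to a free ortho-acyl phenol.
- Comparison: the cycloaddition is as well founded mechanistically as the annulation chosen here and more convergent on ring A, but the overall sequence is longer.

Key step: step 2

Assumption: Candida antarctica lipase B is taken to acylate the pro-S hydroxymethyl group of diol 9, the arm that stays oxygenated in the target; the opposite preference is covered by the fallback for step 6.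

## Route

Step 1
Reactants: 1 1-(5-bromo-2,4-dihydroxyphenyl)ethanone
Product: 2 1-[5-bromo-2-hydroxy-4-(triisopropylsilyloxy)phenyl]ethanone
Conditions: TIPSCl (1.05 equiv), imidazole, DMF, 0 °C to rt
Reagents that add atoms: triisopropylsilyl chloride, CC(C)[Si](Cl)(C(C)C)C(C)C
Why: Silylation of a phenol; the para hydroxyl is the more acidic one and the only one not held in the hydrogen bond to the acetyl group, so one equivalent of the bulky silyl chloride should take it selectively. The ether removes the para-phenoxide that would deactivate the acetyl group in step 2 and the C4 ketone in step 3, and it is the fluoride-labile phenol protection kept to the last step.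

Step 2
Reactants: 2 1-[5-bromo-2-hydroxy-4-(triisopropylsilyloxy)phenyl]ethanone; 3 2,2-dimethyl-1,3-dioxan-5-one
Product: 5 6-bromo-2',2'-dimethyl-7-(triisopropylsilyloxy)spiro[chromane-2,5'-[1,3]dioxan]-4-one, via enone 4 (not isolated)
Conditions: 3 (2 equiv), pyrrolidine (1 equiv), toluene, 4 Å molecular sieves, rt to 60 °C
Reagents that add atoms: none
Why: Kabbe condensation: pyrrolidine converts the acetyl group of 2 into a hydrogen-bonded enamine, which adds to the strongly electrophilic, doubly α-oxygenated carbonyl of 3, and loss of water from the adduct through its iminium ion forms the C2–C3 bond as the β,β-disubstituted enone 4. The ortho phenoxide then adds to the β-carbon of 4 (oxa-Michael), forming O1–C2 and closing ring B in a 6-endo-trig mode, and hydrolysis returns pyrrolidine. The closest known reaction type is the pyrrolidine-mediated condensation of 2-hydroxy-4-alkoxyacetophenones with cyclic ketones to spirochroman-4-ones. No stereocentre is formed, because the new quaternary carbon C2 carries the two identical CH2O arms of the dioxane, so 5 is achiral and nothing has to be controlled here. The selectivity needed is cross- over self-condensation and closure through the right oxygen: only the ortho hydroxyl is free, and it reaches the β-carbon through a six-membered transition state, while the para oxygen is silylated. Self-aldol of 3 is reversible and is drained towards 5, the only conjugated, ring-closed product, helped by the excess of 3. An aprotic solvent is chosen so that the aryl silyl ether is not cleaved by the amine, and the aryl bromide and the acetonide are inert to these conditions.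

Step 3
Reactants: 5 6-bromo-2',2'-dimethyl-7-(triisopropylsilyloxy)spiro[chromane-2,5'-[1,3]dioxan]-4-one
Product: 6 (±)-6-bromo-2',2'-dimethyl-7-(triisopropylsilyloxy)spiro[chromane-2,5'-[1,3]dioxan]-4-ol
Conditions: NaBH4, THF–MeOH (4:1), 0 °C
Reagents that add atoms: none
Why: Borohydride 1,2-reduction of an aryl ketone; the C4 carbinol stereocentre is formed as a racemate and is destroyed in step 4, so no control is needed.

Step 4
Reactants: 6 (±)-6-bromo-2',2'-dimethyl-7-(triisopropylsilyloxy)spiro[chromane-2,5'-[1,3]dioxan]-4-ol
Product: 8 6-bromo-2',2'-dimethyl-7-(triisopropylsilyloxy)spiro[chromene-2,5'-[1,3]dioxane], via mesylate 7 (not isolated)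
Conditions: MsCl, Et3N (4 equiv), CH2Cl2, 0 °C to 40 °C
Reagents that add atoms: none
Why: Mesylation of the benzylic alcohol followed by base-assisted loss of methanesulfonate; ionisation is eased by O1 and the para silyloxy group, and only C3 carries a β-hydrogen, so the conjugated C3=C4 alkene is the sole elimination product. No acid is present, so the acetonide and the silyl ether should persist.

Step 5
Reactants: 8 6-bromo-2',2'-dimethyl-7-(triisopropylsilyloxy)spiro[chromene-2,5'-[1,3]dioxane]
Product: 9 [6-bromo-7-(triisopropylsilyloxy)-2H-chromene-2,2-diyl]dimethanol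
Conditions: AcOH–H2O (4:1), 40 °C
Reagents that add atoms: none
Why: Acid-catalysed acetal hydrolysis; acetic acid is too weak to protonate the styrene-type double bond, so no C4 cation is available for trapping by the freed hydroxymethyl groups, and the aryl triisopropylsilyl ether is stable to it.

Step 6
Reactants: 9 [6-bromo-7-(triisopropylsilyloxy)-2H-chromene-2,2-diyl]dimethanol; 10 vinyl acetate
Product: 11 (S)-[6-bromo-2-(hydroxymethyl)-7-(triisopropylsilyloxy)-2H-chromen-2-yl]methyl acetate
Conditions: immobilised Candida antarctica lipase B (Novozym 435), 10 (3 equiv), MTBE, 30 °C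
Reagents that add atoms: none
Why: Lipase-catalysed enantiotopic-group-selective transesterification, the desymmetrisation known for prochiral 2,2-disubstituted propane-1,3-diols including chroman-2,2-dimethanols; the acyl-enzyme formed from 10 transfers acetyl to one CH2OH arm, and tautomerisation of the released vinyl alcohol makes the transfer irreversible. The C2 stereocentre is set by the enzyme, which tells the arms apart through the different neighbours of C2 (aryl ether O1 against vinylic C3) held rigidly in ring B. A slower second acylation consumes the minor enantiomer preferentially and can raise the enantiomeric purity of 11.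

Step 7
Reactants: 11 (S)-[6-bromo-2-(hydroxymethyl)-7-(triisopropylsilyloxy)-2H-chromen-2-yl]methyl acetate
Product: 12 (R)-[6-bromo-7-(triisopropylsilyloxy)-2-(trifluoromethylsulfonyloxymethyl)-2H-chromen-2-yl]methyl acetate
Conditions: Tf2O, pyridine, CH2Cl2, −78 to −30 °C; cold NaHCO3 work-up, used at once
Reagents that add atoms: trifluoromethanesulfonic anhydride, O=S(=O)(OS(=O)(=O)C(F)(F)F)C(F)(F)F
Why: O-Triflation of a primary alcohol; C2 has no hydrogen, so the neopentyl-type triflate cannot eliminate, and the cold, weakly basic medium avoids 1,3-acetyl migration between the arms, which would racemise 11. The descriptor changes from S to R only because the CH2OTf arm now outranks the CH2OAc arm; no bond to C2 is touched.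

Step 8
Reactants: 12 (R)-[6-bromo-7-(triisopropylsilyloxy)-2-(trifluoromethylsulfonyloxymethyl)-2H-chromen-2-yl]methyl acetate
Product: 14 (R)-[6-bromo-2-methyl-7-(triisopropylsilyloxy)-2H-chromen-2-yl]methanol, via hydroxy triflate 13 (not isolated)
Conditions: LiEt3BH (5 equiv), THF, −78 to 0 °C, 12 added to the hydride; aq. NH4Cl
Reagents that add atoms: none
Why: SN2 displacement of a hindered primary triflate by the strongly nucleophilic hydride LiEt3BH, the standard two-step deoxygenation of neopentyl-type alcohols, with reductive cleavage of the acetate by the same reagent. The aryl bromide, aryl silyl ether and styrene are inert to it at or below 0 °C, and C2 is not involved, so its configuration is kept.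

Step 9
Reactants: 14 (R)-[6-bromo-2-methyl-7-(triisopropylsilyloxy)-2H-chromen-2-yl]methanol
Product: 16 (R)-1-[2-(hydroxymethyl)-2-methyl-7-(triisopropylsilyloxy)-2H-chromen-6-yl]ethanone, via enol ether 15 (not isolated)
Conditions: tributyl(1-ethoxyvinyl)stannane, PdCl2(PPh3)2 (5 mol%), toluene, 90 °C, dark; then 1 M aq. HCl, THF, rt
Reagents that add atoms: tributyl(1-ethoxyvinyl)stannane, CCCC[Sn](CCCC)(CCCC)C(=C)OCC; water, O
Why: Stille coupling of the aryl bromide with a 1-ethoxyvinylstannane as acetyl anion equivalent (oxidative addition, transmetalation, reductive elimination at palladium), then acid hydrolysis of enol ether 15 to the methyl ketone. The stereocentre is a spectator: the C2–O1 bond lies close to the plane of the C3=C4 π system and is poorly aligned for ionisation by zerovalent palladium, and 90 °C is well below the temperatures at which 2H-chromenes open electrocyclically.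

Step 10
Reactants: 17 (E)-ferulic acid
Product: 19 (E)-3-[4-(tert-butyldimethylsilyloxy)-3-methoxyphenyl]prop-2-enoic acid, via silyl ester 18 (not isolated)
Conditions: TBSCl (2.5 equiv), imidazole, DMF, rt; then AcOH–THF–H2O (3:1:1), rt
Reagents that add atoms: tert-butyldimethylsilyl chloride, CC(C)(C)[Si](C)(C)Cl
Why: Silylation of both acidic hydroxyls, then selective hydrolysis of the labile silyl ester 18 in aqueous acetic acid, which leaves the aryl silyl ether; the E double bond is not touched.

Step 11
Reactants: 16 (R)-1-[2-(hydroxymethyl)-2-methyl-7-(triisopropylsilyloxy)-2H-chromen-6-yl]ethanone; 19 (E)-3-[4-(tert-butyldimethylsilyloxy)-3-methoxyphenyl]prop-2-enoic acid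
Product: 20 [(R)-6-acetyl-2-methyl-7-(triisopropylsilyloxy)-2H-chromen-2-yl]methyl (E)-3-[4-(tert-butyldimethylsilyloxy)-3-methoxyphenyl]prop-2-enoate
Conditions: 19 (1.3 equiv), EDC·HCl, DMAP, CH2Cl2, 0 °C to rt
Reagents that add atoms: none
Why: Steglich esterification; the carbodiimide activates 19 and DMAP transfers the acyl group to the only free hydroxyl of 16, a primary neopentyl-type alcohol. Both phenols are silylated, so neither oligomerisation of the acid nor aryl ester formation can compete.

Step 12
Reactants: 20 [(R)-6-acetyl-2-methyl-7-(triisopropylsilyloxy)-2H-chromen-2-yl]methyl (E)-3-[4-(tert-butyldimethylsilyloxy)-3-methoxyphenyl]prop-2-enoate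
Product: 21 [(R)-6-acetyl-7-hydroxy-2-methyl-2H-chromen-2-yl]methyl (E)-3-(4-hydroxy-3-methoxyphenyl)prop-2-enoate
Conditions: TBAF (2.5 equiv), AcOH (3 equiv), THF, 0 °C, dark
Reagents that add atoms: none
Why: Fluoride-induced cleavage of both aryl silyl ethers, driven by the strong Si–F bond; acetic acid buffers the phenoxides so that the cinnamate ester is neither cleaved nor transesterified. The cold, light-protected conditions leave the C2 aryl ether and the E alkene untouched.

## Compound list

1 | 1-(5-bromo-2,4-dihydroxyphenyl)ethanone | CC(=O)c1cc(Br)c(O)cc1O | starting material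
2 | 1-[5-bromo-2-hydroxy-4-(triisopropylsilyloxy)phenyl]ethanone | CC(=O)c1cc(Br)c(O[Si](C(C)C)(C(C)C)C(C)C)cc1O | intermediate
3 | 2,2-dimethyl-1,3-dioxan-5-one | CC1(C)OCC(=O)CO1 | starting material
4 | 1-[5-bromo-2-hydroxy-4-(triisopropylsilyloxy)phenyl]-2-(2,2-dimethyl-1,3-dioxan-5-ylidene)ethanone (enone, formed in the flask) | CC1(C)OCC(=CC(=O)c2cc(Br)c(O[Si](C(C)C)(C(C)C)C(C)C)cc2O)CO1 | intermediate
5 | 6-bromo-2',2'-dimethyl-7-(triisopropylsilyloxy)spiro[chromane-2,5'-[1,3]dioxan]-4-one (achiral) | CC1(C)OCC2(CO1)CC(=O)c1cc(Br)c(O[Si](C(C)C)(C(C)C)C(C)C)cc1O2 | intermediate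
6 | (±)-6-bromo-2',2'-dimethyl-7-(triisopropylsilyloxy)spiro[chromane-2,5'-[1,3]dioxan]-4-ol | CC1(C)OCC2(CO1)CC(O)c1cc(Br)c(O[Si](C(C)C)(C(C)C)C(C)C)cc1O2 | intermediate
7 | (±)-6-bromo-2',2'-dimethyl-7-(triisopropylsilyloxy)spiro[chromane-2,5'-[1,3]dioxan]-4-yl methanesulfonate (formed in the flask) | CC1(C)OCC2(CO1)CC(OS(C)(=O)=O)c1cc(Br)c(O[Si](C(C)C)(C(C)C)C(C)C)cc1O2 | intermediate
8 | 6-bromo-2',2'-dimethyl-7-(triisopropylsilyloxy)spiro[chromene-2,5'-[1,3]dioxane] (achiral 2H-chromene) | CC1(C)OCC2(CO1)C=Cc1cc(Br)c(O[Si](C(C)C)(C(C)C)C(C)C)cc1O2 | intermediate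
9 | [6-bromo-7-(triisopropylsilyloxy)-2H-chromene-2,2-diyl]dimethanol (prochiral) | OCC1(CO)C=Cc2cc(Br)c(O[Si](C(C)C)(C(C)C)C(C)C)cc2O1 | intermediate
10 | vinyl acetate | C=COC(C)=O | starting material
11 | (S)-[6-bromo-2-(hydroxymethyl)-7-(triisopropylsilyloxy)-2H-chromen-2-yl]methyl acetate | CC(=O)OC[C@@]1(CO)C=Cc2cc(Br)c(O[Si](C(C)C)(C(C)C)C(C)C)cc2O1 | intermediate
12 | (R)-[6-bromo-7-(triisopropylsilyloxy)-2-(trifluoromethylsulfonyloxymethyl)-2H-chromen-2-yl]methyl acetate | CC(=O)OC[C@@]1(COS(=O)(=O)C(F)(F)F)C=Cc2cc(Br)c(O[Si](C(C)C)(C(C)C)C(C)C)cc2O1 | intermediate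
13 | (R)-[6-bromo-2-(hydroxymethyl)-7-(triisopropylsilyloxy)-2H-chromen-2-yl]methyl trifluoromethanesulfonate (as its lithium alkoxide, formed in the flask) | OC[C@@]1(COS(=O)(=O)C(F)(F)F)C=Cc2cc(Br)c(O[Si](C(C)C)(C(C)C)C(C)C)cc2O1 | intermediate
14 | (R)-[6-bromo-2-methyl-7-(triisopropylsilyloxy)-2H-chromen-2-yl]methanol | OC[C@@]1(C)C=Cc2cc(Br)c(O[Si](C(C)C)(C(C)C)C(C)C)cc2O1 | intermediate
15 | (R)-[6-(1-ethoxyethenyl)-2-methyl-7-(triisopropylsilyloxy)-2H-chromen-2-yl]methanol (formed in the flask) | OC[C@@]1(C)C=Cc2cc(C(=C)OCC)c(O[Si](C(C)C)(C(C)C)C(C)C)cc2O1 | intermediate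
16 | (R)-1-[2-(hydroxymethyl)-2-methyl-7-(triisopropylsilyloxy)-2H-chromen-6-yl]ethanone | OC[C@@]1(C)C=Cc2cc(C(C)=O)c(O[Si](C(C)C)(C(C)C)C(C)C)cc2O1 | intermediate
17 | (E)-ferulic acid, (E)-3-(4-hydroxy-3-methoxyphenyl)prop-2-enoic acid | COc1cc(/C=C/C(=O)O)ccc1O | starting material
18 | tert-butyldimethylsilyl (E)-3-[4-(tert-butyldimethylsilyloxy)-3-methoxyphenyl]prop-2-enoate (formed in the flask) | COc1cc(/C=C/C(=O)O[Si](C)(C)C(C)(C)C)ccc1O[Si](C)(C)C(C)(C)C | intermediate
19 | (E)-3-[4-(tert-butyldimethylsilyloxy)-3-methoxyphenyl]prop-2-enoic acid | COc1cc(/C=C/C(=O)O)ccc1O[Si](C)(C)C(C)(C)C | intermediate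
20 | [(R)-6-acetyl-2-methyl-7-(triisopropylsilyloxy)-2H-chromen-2-yl]methyl (E)-3-[4-(tert-butyldimethylsilyloxy)-3-methoxyphenyl]prop-2-enoate | COc1cc(/C=C/C(=O)OC[C@@]2(C)C=Cc3cc(C(C)=O)c(O[Si](C(C)C)(C(C)C)C(C)C)cc3O2)ccc1O[Si](C)(C)C(C)(C)C | intermediate
21 | [(R)-6-acetyl-7-hydroxy-2-methyl-2H-chromen-2-yl]methyl (E)-3-(4-hydroxy-3-methoxyphenyl)prop-2-enoate | COc1cc(/C=C/C(=O)OC[C@@]2(C)C=Cc3cc(C(C)=O)c(O)cc3O2)ccc1O | target

## Step count and least certain steps

Total: 12 steps. Longest linear sequence: 11 steps (steps 1 to 9, 11 and 12, from 1); step 10 is the one-step side branch from 17.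

Step 2 (key step). Amine-catalysed self-condensation of the ketone partner, or cleavage of the aryl silyl ether by the amine, could outrun the cross-condensation and ring closure, since the dioxanone readily forms its own enamine. Fallback, from 2 and back at 5: the C2–C3 bond is made with a preformed lithium enolate instead of an enamine. The dianion of 2 (lithium diisopropylamide, LiN(iPr)2, 2.2 equiv, THF, −78 °C) is added to 3 to give the tertiary aldol 1-[5-bromo-2-hydroxy-4-(triisopropylsilyloxy)phenyl]-2-(5-hydroxy-2,2-dimethyl-1,3-dioxan-5-yl)ethanone F1. Dehydration through its trifluoroacetate (trifluoroacetic anhydride, Et3N, then DBU) leads to enone 4, which closes under the same DBU conditions by oxa-Michael addition to 5.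

Step 6. The lipase may acylate the other enantiotopic arm, since the sense of discrimination for this flat bicyclic diol cannot be predicted, or it may discriminate only moderately. Fallback, from 9 and back at 14: if the pro-R arm is acylated, step 6 delivers (R)-[6-bromo-2-(hydroxymethyl)-7-(triisopropylsilyloxy)-2H-chromen-2-yl]methyl acetate F2, and the arms are then sorted chemically.
- Silylation of the free arm (TBSOTf, 2,6-lutidine, −78 °C) gives (S)-[6-bromo-2-(tert-butyldimethylsilyloxymethyl)-7-(triisopropylsilyloxy)-2H-chromen-2-yl]methyl acetate F3.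
- Methanolysis (K2CO3, MeOH, 0 °C) gives (S)-[6-bromo-2-(tert-butyldimethylsilyloxymethyl)-7-(triisopropylsilyloxy)-2H-chromen-2-yl]methanol F4.
- Triflation gives (R)-[6-bromo-2-(tert-butyldimethylsilyloxymethyl)-7-(triisopropylsilyloxy)-2H-chromen-2-yl]methyl trifluoromethanesulfonate F5.
- LiEt3BH gives (R)-{[6-bromo-2-methyl-7-(triisopropylsilyloxy)-2H-chromen-2-yl]methoxy}(tert-butyl)dimethylsilane F6.
- Aqueous HCl in THF removes the primary silyl ether to give 14.

Step 8. Once the acetate is cleaved, intramolecular O-alkylation by the neighbouring alkoxide (closure to a four-membered cyclic ether, favoured by the geminal substitution) may compete with hydride delivery. Participation of the acetate carbonyl could also scramble the two arms. Fallback, from 9 and back at 14: the second arm is given a hydride-stable ether before the substitution. Acetylation of 9 (Ac2O, pyridine, DMAP) gives [6-bromo-7-(triisopropylsilyloxy)-2H-chromene-2,2-diyl]bis(methylene) diacetate F7. Hydrolysis with the same lipase in pH 7 buffer, which under the stated assumption removes the pro-S ester, gives (R)-[6-bromo-2-(hydroxymethyl)-7-(triisopropylsilyloxy)-2H-chromen-2-yl]methyl acetate F2. The sequence described for step 6 then follows through (S)-[6-bromo-2-(tert-butyldimethylsilyloxymethyl)-7-(triisopropylsilyloxy)-2H-chromen-2-yl]methyl acetate F3, (S)-[6-bromo-2-(tert-butyldimethylsilyloxymethyl)-7-(triisopropylsilyloxy)-2H-chromen-2-yl]methanol F4, (R)-[6-bromo-2-(tert-butyldimethylsilyloxymethyl)-7-(triisopropylsilyloxy)-2H-chromen-2-yl]methyl trifluoromethanesulfonate F5 and (R)-{[6-bromo-2-methyl-7-(triisopropylsilyloxy)-2H-chromen-2-yl]methoxy}(tert-butyl)dimethylsilane F6 to 14.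

Step 9. Oxidative addition into the electron-rich, ortho-silyloxy aryl bromide may be slow. Prolonged heating with palladium could then allow Heck-type arylation of the chromene double bond, protodestannylation, or erosion of the C2 configuration. Fallback, from 8 and back at 16: the palladium step is moved ahead of the creation of the stereocentre.
- Stille coupling of 8 gives 6-(1-ethoxyethenyl)-2',2'-dimethyl-7-(triisopropylsilyloxy)spiro[chromene-2,5'-[1,3]dioxane] F8.
- Aqueous HCl in THF hydrolyses both the enol ether and the acetonide to 1-[2,2-bis(hydroxymethyl)-7-(triisopropylsilyloxy)-2H-chromen-6-yl]ethanone F9.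
- Lipase acetylation as in step 6 gives (S)-[6-acetyl-2-(hydroxymethyl)-7-(triisopropylsilyloxy)-2H-chromen-2-yl]methyl acetate F10.
- Triflation gives (R)-[6-acetyl-7-(triisopropylsilyloxy)-2-(trifluoromethylsulfonyloxymethyl)-2H-chromen-2-yl]methyl acetate F11.
- LiEt3BH displaces the triflate, cleaves the acetate and also reduces the ketone, giving 1-[(R)-2-(hydroxymethyl)-2-methyl-7-(triisopropylsilyloxy)-2H-chromen-6-yl]ethanol F12 as a mixture of carbinol epimers.
- Activated MnO2 in CH2Cl2 reoxidises only the benzylic alcohol, giving 16.

## Further compounds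

F1 | step 2 | 1-[5-bromo-2-hydroxy-4-(triisopropylsilyloxy)phenyl]-2-(5-hydroxy-2,2-dimethyl-1,3-dioxan-5-yl)ethanone | CC1(C)OCC(O)(CC(=O)c2cc(Br)c(O[Si](C(C)C)(C(C)C)C(C)C)cc2O)CO1
F2 | step 6 | (R)-[6-bromo-2-(hydroxymethyl)-7-(triisopropylsilyloxy)-2H-chromen-2-yl]methyl acetate | OC[C@@]1(COC(C)=O)C=Cc2cc(Br)c(O[Si](C(C)C)(C(C)C)C(C)C)cc2O1
F3 | step 6 | (S)-[6-bromo-2-(tert-butyldimethylsilyloxymethyl)-7-(triisopropylsilyloxy)-2H-chromen-2-yl]methyl acetate | CC(C)(C)[Si](C)(C)OC[C@@]1(COC(C)=O)C=Cc2cc(Br)c(O[Si](C(C)C)(C(C)C)C(C)C)cc2O1
F4 | step 6 | (S)-[6-bromo-2-(tert-butyldimethylsilyloxymethyl)-7-(triisopropylsilyloxy)-2H-chromen-2-yl]methanol | CC(C)(C)[Si](C)(C)OC[C@@]1(CO)C=Cc2cc(Br)c(O[Si](C(C)C)(C(C)C)C(C)C)cc2O1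
F5 | step 6 | (R)-[6-bromo-2-(tert-butyldimethylsilyloxymethyl)-7-(triisopropylsilyloxy)-2H-chromen-2-yl]methyl trifluoromethanesulfonate | CC(C)(C)[Si](C)(C)OC[C@@]1(COS(=O)(=O)C(F)(F)F)C=Cc2cc(Br)c(O[Si](C(C)C)(C(C)C)C(C)C)cc2O1
F6 | step 6 | (R)-{[6-bromo-2-methyl-7-(triisopropylsilyloxy)-2H-chromen-2-yl]methoxy}(tert-butyl)dimethylsilane | CC(C)(C)[Si](C)(C)OC[C@@]1(C)C=Cc2cc(Br)c(O[Si](C(C)C)(C(C)C)C(C)C)cc2O1
F7 | step 8 | [6-bromo-7-(triisopropylsilyloxy)-2H-chromene-2,2-diyl]bis(methylene) diacetate | CC(=O)OCC1(COC(C)=O)C=Cc2cc(Br)c(O[Si](C(C)C)(C(C)C)C(C)C)cc2O1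
F8 | step 9 | 6-(1-ethoxyethenyl)-2',2'-dimethyl-7-(triisopropylsilyloxy)spiro[chromene-2,5'-[1,3]dioxane] | CC1(C)OCC2(CO1)C=Cc1cc(C(=C)OCC)c(O[Si](C(C)C)(C(C)C)C(C)C)cc1O2
F9 | step 9 | 1-[2,2-bis(hydroxymethyl)-7-(triisopropylsilyloxy)-2H-chromen-6-yl]ethanone | OCC1(CO)C=Cc2cc(C(C)=O)c(O[Si](C(C)C)(C(C)C)C(C)C)cc2O1
F10 | step 9 | (S)-[6-acetyl-2-(hydroxymethyl)-7-(triisopropylsilyloxy)-2H-chromen-2-yl]methyl acetate | CC(=O)OC[C@@]1(CO)C=Cc2cc(C(C)=O)c(O[Si](C(C)C)(C(C)C)C(C)C)cc2O1
F11 | step 9 | (R)-[6-acetyl-7-(triisopropylsilyloxy)-2-(trifluoromethylsulfonyloxymethyl)-2H-chromen-2-yl]methyl acetate | CC(=O)OC[C@@]1(COS(=O)(=O)C(F)(F)F)C=Cc2cc(C(C)=O)c(O[Si](C(C)C)(C(C)C)C(C)C)cc2O1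
F12 | step 9 | 1-[(R)-2-(hydroxymethyl)-2-methyl-7-(triisopropylsilyloxy)-2H-chromen-6-yl]ethanol (both carbinol epimers) | OC[C@@]1(C)C=Cc2cc(C(C)O)c(O[Si](C(C)C)(C(C)C)C(C)C)cc2O1
A1 | alternative 1 | (R)-7-(tert-butyldimethylsilyloxy)-6-hydroxy-6-methyl-3-methylideneheptan-2-one | CC(=O)C(=C)CC[C@@](C)(O)CO[Si](C)(C)C(C)(C)C
A2 | alternative 1 | dimethyl malonate | COC(=O)CC(=O)OC
A3 | alternative 1 | methyl 5-[(R)-4-(tert-butyldimethylsilyloxy)-3-hydroxy-3-methylbutyl]-2,4-dioxocyclohexane-1-carboxylate | COC(=O)C1CC(CC[C@@](C)(O)CO[Si](C)(C)C(C)(C)C)C(=O)CC1=O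
A4 | alternative 2 | (R,Z)-1-{2,4-difluoro-5-[3-hydroxy-4-(4-methoxybenzyloxy)-3-methylbut-1-enyl]phenyl}ethanone | CC(=O)c1cc(/C=C\[C@@](C)(O)COCc2ccc(OC)cc2)c(F)cc1F
A5 | alternative 2 | (R)-1-[7-fluoro-2-(4-methoxybenzyloxymethyl)-2-methyl-2H-chromen-6-yl]ethanone | CC(=O)c1cc2C=C[C@](C)(COCc3ccc(OC)cc3)Oc2cc1F
A6 | alternative 3 | (R)-tert-butyl{[6-(2,2-bis(trimethylsilyloxy)ethenyl)-2-methyl-3,4-dihydro-2H-pyran-2-yl]methoxy}dimethylsilane | C[Si](C)(C)OC(O[Si](C)(C)C)=CC1=CCC[C@](C)(CO[Si](C)(C)C(C)(C)C)O1
A7 | alternative 3 | but-3-yn-2-one | CC(=O)C#C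
A8 | alternative 3 | (R)-1-[2-(tert-butyldimethylsilyloxymethyl)-7-hydroxy-2-methylchroman-6-yl]ethanone | CC(=O)c1cc2CC[C@](C)(CO[Si](C)(C)C(C)(C)C)Oc2cc1O
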